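The tetralin is disconnected at C1–C2, C3–C4 and C1–C8a. The key step exploits a butyrolactone hidden in ring B: C2 and C3 are its β and α carbons and the hydroxymethyl carbons C9 and C9′ its acetal and carbonyl carbons, while C1 serves as a masked acyl anion carrying ring C and C4 as a benzylic electrophile on ring A. In one operation a lithiated aryl dithiane adds to a chiral menthyloxy butenolide and the enolate is benzylated, joining three fragments and fixing C2 and, provisionally, C3. The precursors are the ring C dithiane, the (5R)-menthyloxyfuranone and a ring A benzyl bromide blocked by bromine at C5; ring B closes later at C8a and C3 is then inverted.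

Key step: step 9

Numbering: tetralin numbering is used for the target and late intermediates (C1 bears ring C, C2 and C3 carry C9 and C9′, C4 is the methylene, ring A is C4a–C8a, ring B is the saturated ring); l-menthyl means (1R,2S,5R)-2-isopropyl-5-methylcyclohexyl.

Remark on the chemistry: on a 4-alkoxybenzaldehyde a free 3-hydroxyl directs bromine to its own ortho carbon (as in isovanillin) while alkoxy groups direct para, so the blocking bromine is introduced next to a free hydroxyl that is methylated afterwards; both effects then point at the same carbon.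

**Route**

Step 1
Reactants: 1 3,4,5-trimethoxybenzaldehyde
Product: 2 2-(3,4,5-trimethoxyphenyl)-1,3-dithiane
Conditions: HS(CH2)3SH, BF3·OEt2 (cat.), CH2Cl2, 0 °C → rt
Reagents that add atoms: propane-1,3-dithiol, SCCCS
Why: Lewis-acid-catalysed dithioacetalization of an aromatic aldehyde is a routine condensation and gives the masked acyl anion for C1; no stereocenter is formed.

Step 2
Reactants: 3 furfural
Product: 5 5-hydroxy-2(5H)-furanone, via furfural endoperoxide 4 (not isolated)
Conditions: O2, rose bengal (cat.), visible light, MeOH, rt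
Reagents that add atoms: dioxygen, O=O
Why: In this dye-sensitized photooxygenation singlet oxygen adds across the furan diene in a [4+2] cycloaddition and methanol cleaves the endoperoxide with loss of the formyl carbon as methyl formate, giving the racemic lactol.

Step 3
Reactants: 5 5-hydroxy-2(5H)-furanone; 6 l-menthol
Product: 7 (5R)-5-(l-menthyloxy)-2(5H)-furanone
Conditions: p-TsOH (cat.), toluene, reflux (Dean–Stark); crystallization from hexane, mother liquor re-equilibrated with p-TsOH
Reagents that add atoms: none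
Why: Acid-catalysed acetalization of the lactol gives both acetal epimers, which interconvert under the acid while the (5R) epimer crystallizes, so C5 is set by crystallization-driven enrichment against the fixed menthyl centers.

Step 4
Reactants: 8 3,4,5-trihydroxybenzaldehyde
Product: 9 3,4-bis(benzyloxy)-5-hydroxybenzaldehyde
Conditions: BnBr (2.0 equiv), K2CO3 (2.0 equiv), DMF, 0 °C → rt, argon
Reagents that add atoms: benzyl bromide, BrCc1ccccc1
Why: In this Williamson etherification the 4-hydroxyl para to the formyl group is the most acidic and reacts first, the second benzyl group can only enter at one of the two equivalent flanking hydroxyls, and the monophenol should be separable by chromatography from the mono- and tribenzyl ethers that accompany it.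

Step 5
Reactants: 9 3,4-bis(benzyloxy)-5-hydroxybenzaldehyde
Product: 10 4,5-bis(benzyloxy)-2-bromo-3-hydroxybenzaldehyde
Conditions: Br2 (1.0 equiv), NaOAc, AcOH, rt
Reagents that add atoms: bromine, BrBr
Why: Electrophilic aromatic bromination should occur at C6 of 9, which is ortho to the free hydroxyl and para to the 3-benzyloxy group, in line with the bromination of isovanillin between its hydroxyl and formyl groups.

Step 6
Reactants: 10 4,5-bis(benzyloxy)-2-bromo-3-hydroxybenzaldehyde
Product: 11 4,5-bis(benzyloxy)-2-bromo-3-methoxybenzaldehyde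
Conditions: MeI, K2CO3, DMF, rt
Reagents that add atoms: iodomethane, CI
Why: Williamson O-methylation of the only free phenol fixes the methoxy group (the future C6 substituent) next to the blocking bromine.

Step 7
Reactants: 11 4,5-bis(benzyloxy)-2-bromo-3-methoxybenzaldehyde
Product: 12 [4,5-bis(benzyloxy)-2-bromo-3-methoxyphenyl]methanol
Conditions: NaBH4, MeOH/THF, 0 °C
Reagents that add atoms: none
Why: Borohydride reduction of an aryl aldehyde is chemoselective and leaves the aryl bromide and the benzyl ethers untouched.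

Step 8
Reactants: 12 [4,5-bis(benzyloxy)-2-bromo-3-methoxyphenyl]methanol
Product: 13 4,5-bis(benzyloxy)-2-bromo-3-methoxybenzyl bromide
Conditions: PBr3, CH2Cl2, 0 °C
Reagents that add atoms: phosphorus tribromide, BrP(Br)Br
Why: Conversion of a benzylic alcohol into the bromide with PBr3 (nucleophilic substitution through the phosphite ester) is standard, and the ortho bromine tempers the lability of the electron-rich benzylic bromide.

Step 9
Reactants: 2 2-(3,4,5-trimethoxyphenyl)-1,3-dithiane; 7 (5R)-5-(l-menthyloxy)-2(5H)-furanone; 13 4,5-bis(benzyloxy)-2-bromo-3-methoxybenzyl bromide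
Product: 16 (3R,4R,5R)-3-[4,5-bis(benzyloxy)-2-bromo-3-methoxybenzyl]-5-(l-menthyloxy)-4-[2-(3,4,5-trimethoxyphenyl)-1,3-dithian-2-yl]dihydrofuran-2(3H)-one, via 2-lithio-1,3-dithiane 14 (not isolated), via lithium lactone enolate 15 (not isolated)
Conditions: 2, n-BuLi, THF, −78 → −20 °C; 7, −78 °C; then 13, DMPU, −78 → 0 °C
Reagents that add atoms: none
Why: n-BuLi deprotonates dithiane 2 at C2, the sulfur-stabilized carbanion 14 adds 1,4 to butenolide 7 to form the C1–C2 bond and lithium enolate 15, and 15 is C-benzylated by bromide 13 to form the C3–C4 bond (tandem Michael addition and enolate alkylation). The closest known reaction type is the conjugate addition of lithiated 2-aryl-1,3-dithianes to 5-alkoxy-2(5H)-furanones with benzylation of the enolate in the same flask, the usual entry to dibenzylbutyrolactone lignan skeletons. No ring is closed. The C2 stereocenter is controlled by the acetal carbon, because the nucleophile enters the butenolide face anti to the menthyloxy group, and the C3 stereocenter is controlled by the new dithianyl group, because the bromide approaches the enolate face anti to it, so the all-trans lactone should form as one enantiomer. The step needs 1,4- over 1,2-addition, which the soft and hindered dithianyl anion secures, and C-monoalkylation before retro-Michael loss of the dithiane, which the reactive benzylic bromide, DMPU and low temperature secure; the aryl bromine and benzyl ethers are safe because all n-BuLi is consumed before 13 is added.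

Step 10
Reactants: 16 the dithianyl lactone from step 9
Product: 17 (3R,4R,5R)-3-[4,5-bis(benzyloxy)-2-bromo-3-methoxybenzyl]-5-(l-menthyloxy)-4-(3,4,5-trimethoxybenzoyl)dihydrofuran-2(3H)-one
Conditions: HgO, BF3·OEt2, THF/H2O, rt
Reagents that add atoms: water, O
Why: Thiophilic mercury-assisted hydrolysis of a 2,2-disubstituted dithiane releases the C1 aryl ketone under conditions that the lactone acetal, the benzyl ethers and the aryl bromide tolerate; the C2 center α to the ketone already has the favoured trans arrangement.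

Step 11
Reactants: 17 the keto acetal lactone from step 10
Product: 21 (3R,4R)-3-[4,5-bis(benzyloxy)-2-bromo-3-methoxybenzyl]-4-[hydroxy(3,4,5-trimethoxyphenyl)methyl]dihydrofuran-2(3H)-one, via carbinol acetal lactone 18 (not isolated), via aldehyde carboxylate 19 (not isolated), via dihydroxy carboxylate 20 (not isolated)
Conditions: NaBH4, THF/EtOH, 0 °C; then aq KOH, rt; then aq HCl (pH 2), rt
Reagents that add atoms: none
Why: Borohydride first reduces the ketone so that no β-keto aldehyde is ever exposed, hydroxide then saponifies the lactol ester and the liberated C9 aldehyde is reduced as it forms with release of menthol, and acidification lactonizes the primary C9 hydroxyl onto C9′ (ketone reduction, saponification, aldehyde reduction, lactonization); the C1 carbinol forms as an epimer mixture, which is harmless because C1 is ionized in step 12.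

Step 12
Reactants: 21 the hydroxy lactone from step 11
Product: 23 (3aR,4S,9aR)-5,6-bis(benzyloxy)-8-bromo-7-methoxy-4-(3,4,5-trimethoxyphenyl)-3a,4,9,9a-tetrahydronaphtho[2,3-c]furan-1(3H)-one, via benzylic cation 22 (not isolated)
Conditions: TFA, CH2Cl2, 0 °C → rt
Reagents that add atoms: none
Why: In this intramolecular Friedel–Crafts alkylation TFA ionizes the C1 carbinol to a cation stabilized by ring C and ring A attacks through C8a, the only open position next to the tether (para to the C6 methoxy group, C5 being blocked by bromine), with ring C settling trans to the C2 lactone methylene in the chair-like closure, which sets C1.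

Step 13
Reactants: 23 the trans-fused tetralin lactone from step 12
Product: 25 (3aR,4S,9aS)-5,6-bis(benzyloxy)-8-bromo-7-methoxy-4-(3,4,5-trimethoxyphenyl)-3a,4,9,9a-tetrahydronaphtho[2,3-c]furan-1(3H)-one, via potassium lactone enolate 24 (not isolated)
Conditions: t-BuOK (0.2 equiv), t-BuOH/THF, rt; then AcOH
Reagents that add atoms: none
Why: Reversible enolization at C3, the only acidic stereocenter, should drain the strained trans-fused lactone into the cis-fused one, which also lets ring C tilt away from the C8 benzyloxy group; this is the known base epimerization of trans-fused aryltetralin lactones (the α- to β-conidendrin type) and inverts C3 only.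

Step 14
Reactants: 25 the cis-fused tetralin lactone from step 13
Product: 26 [(1S,2R,3S)-7,8-bis(benzyloxy)-5-bromo-6-methoxy-1-(3,4,5-trimethoxyphenyl)-1,2,3,4-tetrahydronaphthalene-2,3-diyl]dimethanol
Conditions: LiAlH4, THF, 0 °C → rt
Reagents that add atoms: none
Why: Hydride reduction of the lactone gives the 2,3-cis diol without touching a stereocenter; partial loss of the aryl bromine would be harmless at this stage.

Step 15
Reactants: 26 the protected bromo diol from step 14
Product: 27 (1S,2R,3S)-2,3-bis(hydroxymethyl)-6-methoxy-1-(3,4,5-trimethoxyphenyl)-1,2,3,4-tetrahydronaphthalene-7,8-diol (target)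
Conditions: H2 (1 atm), Pd/C, Et3N, MeOH/EtOAc, rt; work-up under argon
Reagents that add atoms: none
Why: Catalytic hydrogenolysis removes both benzyl ethers and, with the amine as acid scavenger, the blocking aryl bromine in one operation, while the methyl ethers and the three stereocenters are inert.

**Compound list**

1 | 3,4,5-trimethoxybenzaldehyde | COc1cc(C=O)cc(OC)c1OC | starting material
2 | 2-(3,4,5-trimethoxyphenyl)-1,3-dithiane | COc1cc(C2SCCCS2)cc(OC)c1OC | intermediate
3 | furfural | O=Cc1ccco1 | starting material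
4 | furfural endoperoxide (2,3,7-trioxabicyclo[2.2.1]hept-5-ene-1-carbaldehyde, racemic) | O=CC12OOC(C=C1)O2 | intermediate
5 | 5-hydroxy-2(5H)-furanone (racemic) | O=C1OC(O)C=C1 | intermediate
6 | l-menthol, (1R,2S,5R)-2-isopropyl-5-methylcyclohexanol | CC(C)[C@@H]1CC[C@@H](C)C[C@H]1O | starting material
7 | (5R)-5-(l-menthyloxy)-2(5H)-furanone | O=C1O[C@@H](O[C@@H]2C[C@H](C)CC[C@H]2C(C)C)C=C1 | intermediate
8 | 3,4,5-trihydroxybenzaldehyde | O=Cc1cc(O)c(O)c(O)c1 | starting material
9 | 3,4-bis(benzyloxy)-5-hydroxybenzaldehyde | O=Cc1cc(O)c(OCc2ccccc2)c(OCc2ccccc2)c1 | intermediate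
10 | 4,5-bis(benzyloxy)-2-bromo-3-hydroxybenzaldehyde | O=Cc1cc(OCc2ccccc2)c(OCc2ccccc2)c(O)c1Br | intermediate
11 | 4,5-bis(benzyloxy)-2-bromo-3-methoxybenzaldehyde | O=Cc1cc(OCc2ccccc2)c(OCc2ccccc2)c(OC)c1Br | intermediate
12 | [4,5-bis(benzyloxy)-2-bromo-3-methoxyphenyl]methanol | OCc1cc(OCc2ccccc2)c(OCc2ccccc2)c(OC)c1Br | intermediate
13 | 4,5-bis(benzyloxy)-2-bromo-3-methoxybenzyl bromide | BrCc1cc(OCc2ccccc2)c(OCc2ccccc2)c(OC)c1Br | intermediate
14 | 2-lithio-2-(3,4,5-trimethoxyphenyl)-1,3-dithiane | COc1cc(C2([Li])SCCCS2)cc(OC)c1OC | intermediate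
15 | lithium enolate of (4R,5R)-5-(l-menthyloxy)-4-[2-(3,4,5-trimethoxyphenyl)-1,3-dithian-2-yl]dihydrofuran-2(3H)-one (4,5-trans) | [Li]OC1=C[C@@H](C2(c3cc(OC)c(OC)c(OC)c3)SCCCS2)[C@H](O[C@@H]2C[C@H](C)CC[C@H]2C(C)C)O1 | intermediate
16 | (3R,4R,5R)-3-[4,5-bis(benzyloxy)-2-bromo-3-methoxybenzyl]-5-(l-menthyloxy)-4-[2-(3,4,5-trimethoxyphenyl)-1,3-dithian-2-yl]dihydrofuran-2(3H)-one (3,4-trans, 4,5-trans) | O=C1O[C@@H](O[C@@H]2C[C@H](C)CC[C@H]2C(C)C)[C@H](C2(c3cc(OC)c(OC)c(OC)c3)SCCCS2)[C@H]1Cc1cc(OCc2ccccc2)c(OCc2ccccc2)c(OC)c1Br | intermediate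
17 | (3R,4R,5R)-3-[4,5-bis(benzyloxy)-2-bromo-3-methoxybenzyl]-5-(l-menthyloxy)-4-(3,4,5-trimethoxybenzoyl)dihydrofuran-2(3H)-one | O=C1O[C@@H](O[C@@H]2C[C@H](C)CC[C@H]2C(C)C)[C@H](C(=O)c2cc(OC)c(OC)c(OC)c2)[C@H]1Cc1cc(OCc2ccccc2)c(OCc2ccccc2)c(OC)c1Br | intermediate
18 | (3R,4S,5R)-3-[4,5-bis(benzyloxy)-2-bromo-3-methoxybenzyl]-4-[hydroxy(3,4,5-trimethoxyphenyl)methyl]-5-(l-menthyloxy)dihydrofuran-2(3H)-one (carbinol epimers) | O=C1O[C@@H](O[C@@H]2C[C@H](C)CC[C@H]2C(C)C)[C@H](C(O)c2cc(OC)c(OC)c(OC)c2)[C@H]1Cc1cc(OCc2ccccc2)c(OCc2ccccc2)c(OC)c1Br | intermediate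
19 | potassium (2R,3S)-2-[4,5-bis(benzyloxy)-2-bromo-3-methoxybenzyl]-3-formyl-4-hydroxy-4-(3,4,5-trimethoxyphenyl)butanoate (carbinol epimers) | [K+].[O-]C(=O)[C@H](Cc1cc(OCc2ccccc2)c(OCc2ccccc2)c(OC)c1Br)[C@H](C=O)C(O)c1cc(OC)c(OC)c(OC)c1 | intermediate
20 | potassium (2R,3R)-2-[4,5-bis(benzyloxy)-2-bromo-3-methoxybenzyl]-4-hydroxy-3-(hydroxymethyl)-4-(3,4,5-trimethoxyphenyl)butanoate (carbinol epimers) | [K+].[O-]C(=O)[C@H](Cc1cc(OCc2ccccc2)c(OCc2ccccc2)c(OC)c1Br)[C@H](CO)C(O)c1cc(OC)c(OC)c(OC)c1 | intermediate
21 | (3R,4R)-3-[4,5-bis(benzyloxy)-2-bromo-3-methoxybenzyl]-4-[hydroxy(3,4,5-trimethoxyphenyl)methyl]dihydrofuran-2(3H)-one (trans lactone, carbinol epimers) | O=C1OC[C@H](C(O)c2cc(OC)c(OC)c(OC)c2)[C@H]1Cc1cc(OCc2ccccc2)c(OCc2ccccc2)c(OC)c1Br | intermediate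
22 | C1 benzylic cation derived from 21 | O=C1OC[C@H]([CH+]c2cc(OC)c(OC)c(OC)c2)[C@H]1Cc1cc(OCc2ccccc2)c(OCc2ccccc2)c(OC)c1Br | intermediate
23 | (3aR,4S,9aR)-5,6-bis(benzyloxy)-8-bromo-7-methoxy-4-(3,4,5-trimethoxyphenyl)-3a,4,9,9a-tetrahydronaphtho[2,3-c]furan-1(3H)-one (1,2-trans, 2,3-trans in tetralin numbering) | COc1c(Br)c2c(c(OCc3ccccc3)c1OCc1ccccc1)[C@H](c1cc(OC)c(OC)c(OC)c1)[C@H]1COC(=O)[C@@H]1C2 | intermediate
24 | potassium enolate of lactone 23 (C3 planar) | COc1c(Br)c2c(c(OCc3ccccc3)c1OCc1ccccc1)[C@H](c1cc(OC)c(OC)c(OC)c1)[C@H]1COC([O-])=C1C2.[K+] | intermediate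
25 | (3aR,4S,9aS)-5,6-bis(benzyloxy)-8-bromo-7-methoxy-4-(3,4,5-trimethoxyphenyl)-3a,4,9,9a-tetrahydronaphtho[2,3-c]furan-1(3H)-one (1,2-trans, 2,3-cis) | COc1c(Br)c2c(c(OCc3ccccc3)c1OCc1ccccc1)[C@H](c1cc(OC)c(OC)c(OC)c1)[C@H]1COC(=O)[C@H]1C2 | intermediate
26 | [(1S,2R,3S)-7,8-bis(benzyloxy)-5-bromo-6-methoxy-1-(3,4,5-trimethoxyphenyl)-1,2,3,4-tetrahydronaphthalene-2,3-diyl]dimethanol | COc1c(Br)c2c(c(OCc3ccccc3)c1OCc1ccccc1)[C@H](c1cc(OC)c(OC)c(OC)c1)[C@@H](CO)[C@@H](CO)C2 | intermediate
27 | (1S,2R,3S)-2,3-bis(hydroxymethyl)-6-methoxy-1-(3,4,5-trimethoxyphenyl)-1,2,3,4-tetrahydronaphthalene-7,8-diol | COc1cc2c(c(O)c1O)[C@H](c1cc(OC)c(OC)c(OC)c1)[C@@H](CO)[C@@H](CO)C2 | target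

**Counts and risks**

Total step count: 15. Longest linear sequence: 12 steps (8 to 27 through steps 4–9 and 10–15).

Steps most likely to fail:

Step 9. The hindered lactone enolate may be benzylated too slowly, so that retro-Michael reversal or proton transfer competes and the three-component coupling stalls after the conjugate addition. Fallback: split the one-flask process into two discrete operations. Setting out from 2 and 7, the enolate is quenched with aq NH4Cl at −78 °C and the conjugate adduct (4R,5R)-5-(l-menthyloxy)-4-[2-(3,4,5-trimethoxyphenyl)-1,3-dithian-2-yl]dihydrofuran-2(3H)-one F1 is isolated and purified. F1 is then deprotonated with LiN(i-Pr)2 in THF/DMPU at −78 °C and alkylated with 13, again anti to the dithianyl group, which returns to the route at 16.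

Step 11. While the C9 aldehyde is free under hydroxide it is a β-hydroxy aldehyde, so epimerization at C2, retro-aldol cleavage or dehydration can compete with its reduction, and on acidification the acid may lactonize onto the C1 hydroxyl instead of the C9 hydroxyl. Fallback: close ring B before unmasking C9. Setting out from 17, only the ketone is reduced (NaBH4, EtOH, 0 °C, no hydroxide) and 18 is isolated. TFA in CH2Cl2 then performs the Friedel–Crafts closure with the acetal in place to give (3R,3aR,4S,9aR)-5,6-bis(benzyloxy)-8-bromo-7-methoxy-3-(l-menthyloxy)-4-(3,4,5-trimethoxyphenyl)-3a,4,9,9a-tetrahydronaphtho[2,3-c]furan-1(3H)-one F2. NaBH4/aq KOH followed by HCl converts F2, which has no C1 hydroxyl and only one possible lactone, into 23, where the route is rejoined.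

Step 12. Ring closure onto the bromine-deactivated ring A must give a strained trans-fused lactone with ring C pressed against the C8 benzyloxy group; if it is slow, long exposure to acid can erode the benzyl ethers and the trans selectivity at C1. Fallback: invert C3 before the ring is closed, so that the closure leads to the relaxed cis-fused lactone. Setting out from 21, the carbinol is silylated (TBSOTf, 2,6-lutidine, CH2Cl2) to give the (3R,4R) silyl ether (3R,4R)-3-[4,5-bis(benzyloxy)-2-bromo-3-methoxybenzyl]-4-[(tert-butyldimethylsilyloxy)(3,4,5-trimethoxyphenyl)methyl]dihydrofuran-2(3H)-one F3. Its lithium enolate (LiN(i-Pr)2, THF, −78 °C) is protonated kinetically with 2,6-di-tert-butyl-4-methylphenol on the face anti to the C2 substituent to give the cis lactone (3S,4R)-3-[4,5-bis(benzyloxy)-2-bromo-3-methoxybenzyl]-4-[(tert-butyldimethylsilyloxy)(3,4,5-trimethoxyphenyl)methyl]dihydrofuran-2(3H)-one F4. TFA in CH2Cl2 then ionizes C1 with loss of the silyl group and closes ring B at C8a, returning to the route at 25 and making step 13 unnecessary.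

**Further compounds**

F1 | step 9 | (4R,5R)-5-(l-menthyloxy)-4-[2-(3,4,5-trimethoxyphenyl)-1,3-dithian-2-yl]dihydrofuran-2(3H)-one | O=C1O[C@@H](O[C@@H]2C[C@H](C)CC[C@H]2C(C)C)[C@H](C2(c3cc(OC)c(OC)c(OC)c3)SCCCS2)C1
F2 | step 11 | (3R,3aR,4S,9aR)-5,6-bis(benzyloxy)-8-bromo-7-methoxy-3-(l-menthyloxy)-4-(3,4,5-trimethoxyphenyl)-3a,4,9,9a-tetrahydronaphtho[2,3-c]furan-1(3H)-one | COc1c(Br)c2c(c(OCc3ccccc3)c1OCc1ccccc1)[C@H](c1cc(OC)c(OC)c(OC)c1)[C@H]1[C@H](O[C@@H]3C[C@H](C)CC[C@H]3C(C)C)OC(=O)[C@@H]1C2
F3 | step 12 | (3R,4R)-3-[4,5-bis(benzyloxy)-2-bromo-3-methoxybenzyl]-4-[(tert-butyldimethylsilyloxy)(3,4,5-trimethoxyphenyl)methyl]dihydrofuran-2(3H)-one | O=C1OC[C@H](C(O[Si](C)(C)C(C)(C)C)c2cc(OC)c(OC)c(OC)c2)[C@H]1Cc1cc(OCc2ccccc2)c(OCc2ccccc2)c(OC)c1Br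
F4 | step 12 | (3S,4R)-3-[4,5-bis(benzyloxy)-2-bromo-3-methoxybenzyl]-4-[(tert-butyldimethylsilyloxy)(3,4,5-trimethoxyphenyl)methyl]dihydrofuran-2(3H)-one | O=C1OC[C@H](C(O[Si](C)(C)C(C)(C)C)c2cc(OC)c(OC)c(OC)c2)[C@@H]1Cc1cc(OCc2ccccc2)c(OCc2ccccc2)c(OC)c1Br
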